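**Plan**

- Retrosynthesis: the benzyl ethers and the 5-O-methyl group of the flavanone are removed last. Ring C of the flavanone is then cut at O1–C2 and C4–C4a, giving 3,5-dimethoxyphenol (ring A) and a cinnamoyl chloride that already carries the protected flavone and the diaryl ether.
- That acid is cut further at the flavone pyranone ring, at the chalcone C=C (aldol) and at the diaryl ether C–O bond.
- Forward order: diaryl ether, chalcone, flavone ring, acyl chloride, flavanone ring C fused onto ring A, global deprotection.
- Enabling feature: ring A is a symmetrical 3,5-dioxygenated phenol, so O1 and either ortho carbon (C4a) form a 1,3-C,O-dinucleophile. It matches the acyl carbon C4 and the β-carbon C2 of the cinnamoyl unit, and the 5-methoxy group next to C4=O is the one that chelation removes at the end.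
- Stereochemistry: the single stereocentre C2 (S) is set in the key step by a cinchona-derived bifunctional thiourea (addition of O1 to the Si face of C2). No basic conditions follow.

Key step: step 6

Remark: flavonoid numbering is used throughout (O1, C2, C3, C4, C4a, C5 to C8, C8a; primed numbers at the chalcone stage).

**Route**

Step 1
Reactants: 1 1-(2,4,6-trihydroxyphenyl)ethan-1-one
Product: 2 1-[2,4-bis(benzyloxy)-6-hydroxyphenyl]ethan-1-one
Conditions: BnBr (2.1 equiv), K2CO3, DMF, rt to 60 °C
Reagents that add atoms: benzyl bromide, BrCc1ccccc1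
Why: Williamson etherification with two equivalents of benzyl bromide should alkylate the 4-OH and one ortho OH, while the remaining ortho OH is hydrogen-bonded to the acetyl carbonyl and stays free.

Step 2
Reactants: 3 4-(benzyloxy)-3-hydroxybenzaldehyde; 4 methyl (2E)-3-(4-bromophenyl)prop-2-enoate
Product: 5 methyl (2E)-3-{4-[2-(benzyloxy)-5-formylphenoxy]phenyl}prop-2-enoate
Conditions: CuI (10 mol%), pyridine-2-carboxylic acid (20 mol%), K3PO4, DMSO, 90 °C
Reagents that add atoms: none
Why: Cu-catalysed Ullmann-type diaryl ether coupling of the phenol with the acrylate-activated aryl bromide should form the C–O bond, with aldehyde, ester and benzyl ether inert to K3PO4 in DMSO.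

Step 3
Reactants: 2 1-[2,4-bis(benzyloxy)-6-hydroxyphenyl]ethan-1-one; 5 methyl (2E)-3-{4-[2-(benzyloxy)-5-formylphenoxy]phenyl}prop-2-enoate
Product: 6 (2E)-3-{4-[2-(benzyloxy)-5-{(1E)-3-[2,4-bis(benzyloxy)-6-hydroxyphenyl]-3-oxoprop-1-en-1-yl}phenoxy]phenyl}prop-2-enoic acid
Conditions: KOH (50% aq.), EtOH, rt; then aq. HCl
Reagents that add atoms: potassium hydroxide, [K+].[OH-]
Why: Claisen–Schmidt aldol condensation of the acetophenone enolate with the non-enolisable aldehyde should give the (E)-2'-hydroxychalcone by E1cB dehydration, and the same aqueous hydroxide saponifies the methyl ester so that the acid is obtained on acidification.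

Step 4
Reactants: 6 the chalcone acid of step 3
Product: 7 (2E)-3-(4-{2-(benzyloxy)-5-[5,7-bis(benzyloxy)-4-oxo-4H-chromen-2-yl]phenoxy}phenyl)prop-2-enoic acid
Conditions: I2 (10 mol%), DMSO, 130 °C
Reagents that add atoms: none
Why: Iodine-catalysed oxidative cyclisation of the 2'-hydroxychalcone in DMSO (6-endo oxa-Michael addition, α-iodination, loss of HI, reoxidation of HI by DMSO) should give the flavone, with the benzyl ethers and the acrylic acid expected to tolerate catalytic iodine.

Step 5
Reactants: 7 the flavone acid of step 4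
Product: 8 (2E)-3-(4-{2-(benzyloxy)-5-[5,7-bis(benzyloxy)-4-oxo-4H-chromen-2-yl]phenoxy}phenyl)prop-2-enoyl chloride
Conditions: (COCl)2 (1.2 equiv), DMF (cat.), CH2Cl2, 0 °C to rt; evaporation, used crude
Reagents that add atoms: oxalyl chloride, ClC(=O)C(=O)Cl
Why: Vilsmeier-type activation of the carboxylic acid by oxalyl chloride with catalytic DMF should give the acyl chloride with gaseous by-products only, so that no Lewis base is carried into the next step.

Step 6
Reactants: 8 the acyl chloride of step 5; 9 3,5-dimethoxyphenol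
Product: 12 (2S)-2-(4-{2-(benzyloxy)-5-[5,7-bis(benzyloxy)-4-oxo-4H-chromen-2-yl]phenoxy}phenyl)-5,7-dimethoxy-2,3-dihydro-4H-chromen-4-one, via bromomagnesium 3,5-dimethoxyphenolate 10 (not isolated), via 2'-hydroxychalcone 11 (not isolated)
Conditions: 9, EtMgBr (1.05 equiv), Et2O then toluene, 0 °C to rt; 8, toluene/CH2Cl2, 0 °C to rt; then 1,4-dioxane, the N-[3,5-bis(trifluoromethyl)phenyl]thiourea of 9-amino-9-deoxy-epi-quinidine or 9-amino-9-deoxy-epi-quinine (10 mol%, whichever pseudo-enantiomer leads to (2S)-12), −20 °C
Reagents that add atoms: none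
Why: Proposed new method: a one-flask formal [3+3] annulation in which phenolate 10 binds the acyl chloride at magnesium and delivers the cinnamoyl group to the ortho carbon through a six-membered cyclic transition state (C4–C4a bond), rearomatisation gives chalcone 11, and after the magnesium halide is precipitated with dioxane the cinchona thiourea closes the O1–C2 bond by conjugate addition of the phenol to the enone. The closest known reaction types are the metal-template ortho-acylation of magnesium phenolates with α,β-unsaturated acyl chlorides to give 2'-hydroxychalcones and the amine–thiourea-catalysed enantioselective cyclisation of 2'-hydroxychalcones to flavanones; their union in one flask on this substrate class is the new element. Ring C closes by 6-endo-trig oxa-Michael addition followed by enol-to-ketone tautomerisation. The C2 stereocentre is controlled by the catalyst alone: the thiourea N–H bonds hold the enone carbonyl while the quinuclidine nitrogen activates the 2'-OH, so that with the chosen pseudo-enantiomer O1 is expected to add to the Si face of C2 and give the 2S configuration. The step needs ortho C-acylation in place of O-acylation, para-acylation or conjugate C-alkylation to a 4-aryldihydrocoumarin, which the magnesium template, the aprotic weakly coordinating solvent and the symmetrical phenol with two equivalent ortho carbons should secure. It also needs the catalysed closure to outrun the racemic background and the retro-Michael reaction, which the 6'-methoxy group should favour by twisting the aryl ketone out of conjugation and shifting the equilibrium to the flavanone at low temperature.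

Step 7
Reactants: 12 the protected flavanone–flavone of step 6
Product: 13 (2S)-2-{4-[5-(5,7-dihydroxy-4-oxo-4H-chromen-2-yl)-2-hydroxyphenoxy]phenyl}-5-hydroxy-7-methoxy-2,3-dihydro-4H-chromen-4-one
Conditions: BCl3 (excess), pentamethylbenzene, CH2Cl2, −78 °C to 0 °C; MeOH quench
Reagents that add atoms: none
Why: Lewis-acid ether cleavage with BCl3 should remove the three aryl benzyl ethers at low temperature (pentamethylbenzene traps the benzyl cations) and, on warming to 0 °C, only the 5-methoxy group that chelates boron together with the C4 carbonyl, so that the 7-methoxy group and the C2 stereocentre are expected to survive these non-basic conditions.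

**Compound list**

1 | 1-(2,4,6-trihydroxyphenyl)ethan-1-one | CC(=O)c1c(O)cc(O)cc1O | starting material
2 | 1-[2,4-bis(benzyloxy)-6-hydroxyphenyl]ethan-1-one | CC(=O)c1c(O)cc(OCc2ccccc2)cc1OCc1ccccc1 | intermediate
3 | 4-(benzyloxy)-3-hydroxybenzaldehyde | O=Cc1ccc(OCc2ccccc2)c(O)c1 | starting material
4 | methyl (2E)-3-(4-bromophenyl)prop-2-enoate | COC(=O)/C=C/c1ccc(Br)cc1 | starting material
5 | methyl (2E)-3-{4-[2-(benzyloxy)-5-formylphenoxy]phenyl}prop-2-enoate | COC(=O)/C=C/c1ccc(Oc2cc(C=O)ccc2OCc2ccccc2)cc1 | intermediate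
6 | (2E)-3-{4-[2-(benzyloxy)-5-{(1E)-3-[2,4-bis(benzyloxy)-6-hydroxyphenyl]-3-oxoprop-1-en-1-yl}phenoxy]phenyl}prop-2-enoic acid | OC(=O)/C=C/c1ccc(Oc2cc(/C=C/C(=O)c3c(O)cc(OCc4ccccc4)cc3OCc3ccccc3)ccc2OCc2ccccc2)cc1 | intermediate
7 | (2E)-3-(4-{2-(benzyloxy)-5-[5,7-bis(benzyloxy)-4-oxo-4H-chromen-2-yl]phenoxy}phenyl)prop-2-enoic acid | OC(=O)/C=C/c1ccc(Oc2cc(-c3cc(=O)c4c(OCc5ccccc5)cc(OCc5ccccc5)cc4o3)ccc2OCc2ccccc2)cc1 | intermediate
8 | (2E)-3-(4-{2-(benzyloxy)-5-[5,7-bis(benzyloxy)-4-oxo-4H-chromen-2-yl]phenoxy}phenyl)prop-2-enoyl chloride | O=C(Cl)/C=C/c1ccc(Oc2cc(-c3cc(=O)c4c(OCc5ccccc5)cc(OCc5ccccc5)cc4o3)ccc2OCc2ccccc2)cc1 | intermediate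
9 | 3,5-dimethoxyphenol | COc1cc(O)cc(OC)c1 | starting material
10 | bromomagnesium 3,5-dimethoxyphenolate | COc1cc(O[Mg]Br)cc(OC)c1 | intermediate
11 | (2E)-3-(4-{2-(benzyloxy)-5-[5,7-bis(benzyloxy)-4-oxo-4H-chromen-2-yl]phenoxy}phenyl)-1-(2-hydroxy-4,6-dimethoxyphenyl)prop-2-en-1-one | COc1cc(O)c(C(=O)/C=C/c2ccc(Oc3cc(-c4cc(=O)c5c(OCc6ccccc6)cc(OCc6ccccc6)cc5o4)ccc3OCc3ccccc3)cc2)c(OC)c1 | intermediate
12 | (2S)-2-(4-{2-(benzyloxy)-5-[5,7-bis(benzyloxy)-4-oxo-4H-chromen-2-yl]phenoxy}phenyl)-5,7-dimethoxy-2,3-dihydro-4H-chromen-4-one | COc1cc(OC)c2c(c1)O[C@H](c1ccc(Oc3cc(-c4cc(=O)c5c(OCc6ccccc6)cc(OCc6ccccc6)cc5o4)ccc3OCc3ccccc3)cc1)CC2=O | intermediate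
13 | (2S)-2-{4-[5-(5,7-dihydroxy-4-oxo-4H-chromen-2-yl)-2-hydroxyphenoxy]phenyl}-5-hydroxy-7-methoxy-2,3-dihydro-4H-chromen-4-one | COc1cc(O)c2c(c1)O[C@H](c1ccc(Oc3cc(-c4cc(=O)c5c(O)cc(O)cc5o4)ccc3O)cc1)CC2=O | target

**Summary**

Total steps: 7. Longest linear sequence: 6 steps (3 + 4 to 5, then 6, 7, 8, 12, 13; the branch from 1 is equally long).

Steps most likely to fail:

1. Step 6 (proposed new method). The phenolate may be acylated at oxygen instead of carbon. Residual magnesium salts may disturb the bifunctional catalyst. Facial selection in the ring closure may be poor, through racemic background closure or retro-Michael erosion; choosing the pseudo-enantiomer of the catalyst by trial would address only the sense. Fallback with known chemistry, setting out from 8 and 9 and coming back at 12: the magnesium-template acylation is run alone and worked up with aqueous acid, and chalcone 11 is isolated. NaOAc in refluxing EtOH closes it to the racemic protected flavanone F1. Kinetic resolution by asymmetric transfer hydrogenation with RhCl(C5Me5)[(1R,2R)-TsNCHPhCHPhNH2] and HCO2H/Et3N should reduce the 2R enantiomer, with hydride delivered anti to the 2-aryl group, to the (2R,4R)-cis-flavan-4-ol F2. The 2S ketone 12 is left behind and is separated by chromatography.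

2. Step 7. Lewis-acid-assisted opening of ring C may erode the configuration at C2. The large excess of BCl3 may also cleave the 7-methoxy group, or the electron-rich rings may be C-benzylated. Fallback setting out from 12 and coming back at 13: hydrogenolysis (H2, Pd on carbon, THF/EtOAc, rt) removes the three benzyl groups under neutral conditions to give the debenzylated 5,7-dimethoxyflavanone F3. A separate chelation-controlled demethylation of the 5-methoxy group with a small excess of BCl3 in CH2Cl2 at −20 °C then gives 13.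

3. Step 4. The HI formed may remove the 5-benzyl ether, or iodine may attack the acrylic acid double bond at 130 °C. Fallback setting out from 6 and coming back at 7: NaOAc in refluxing EtOH isomerises the chalcone to the racemic flavanone acid F4. Dehydrogenation with 2,3-dichloro-5,6-dicyano-1,4-benzoquinone in refluxing dioxane then introduces the C2–C3 double bond without iodine or acid.

Further compounds
F1 | step 6 | (2RS)-2-(4-{2-(benzyloxy)-5-[5,7-bis(benzyloxy)-4-oxo-4H-chromen-2-yl]phenoxy}phenyl)-5,7-dimethoxy-2,3-dihydro-4H-chromen-4-one | COc1cc(OC)c2c(c1)OC(c1ccc(Oc3cc(-c4cc(=O)c5c(OCc6ccccc6)cc(OCc6ccccc6)cc5o4)ccc3OCc3ccccc3)cc1)CC2=O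
F2 | step 6 | (2R,4R)-2-(4-{2-(benzyloxy)-5-[5,7-bis(benzyloxy)-4-oxo-4H-chromen-2-yl]phenoxy}phenyl)-5,7-dimethoxy-3,4-dihydro-2H-chromen-4-ol | COc1cc(OC)c2c(c1)O[C@@H](c1ccc(Oc3cc(-c4cc(=O)c5c(OCc6ccccc6)cc(OCc6ccccc6)cc5o4)ccc3OCc3ccccc3)cc1)C[C@H]2O
F3 | step 7 | (2S)-2-{4-[5-(5,7-dihydroxy-4-oxo-4H-chromen-2-yl)-2-hydroxyphenoxy]phenyl}-5,7-dimethoxy-2,3-dihydro-4H-chromen-4-one | COc1cc(OC)c2c(c1)O[C@H](c1ccc(Oc3cc(-c4cc(=O)c5c(O)cc(O)cc5o4)ccc3O)cc1)CC2=O
F4 | step 4 | (2E)-3-(4-{2-(benzyloxy)-5-[5,7-bis(benzyloxy)-4-oxo-3,4-dihydro-2H-chromen-2-yl]phenoxy}phenyl)prop-2-enoic acid (racemic) | OC(=O)/C=C/c1ccc(Oc2cc(C3CC(=O)c4c(OCc5ccccc5)cc(OCc5ccccc5)cc4O3)ccc2OCc2ccccc2)cc1
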